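(The numbers belong to no real substance; the flask was simulated.)

Over 6.0 s, at 90 °C or in alpha's addition at 70 °C, these flasks turn electrophile into target with a nucleophile that the acid set free also takes away.

| flask | electrophile | nucleophile | free base | protic impurity | temperature | time | remark |
|---|---|---|---|---|---|---|---|
| theta | 0.10 M | 0.105 M (fed, over 2.5 s) | 0.120 M | 0.0100 M | 90 °C | 6.0 s | all else is in the flask from the start; the feed brings no volume worth counting |
| zeta | 0.10 M (in portions, 5, over 2.5 s) | 0.105 M | 0.120 M | 0.0100 M | 90 °C | 6.0 s | first portion at the start, last at 2.5 s |
| alpha | 0.10 M (fed, over 2.5 s) | 0.105 M | 0.120 M | 0.0100 M |  | 6.0 s | the addition at 70 °C, then warmed to 90 °C; the feed brings no volume worth counting |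
| eta | 0.10 M (fed, over 2.5 s) | 0.105 M | 0.120 M | 0.0100 M | 90 °C | 6.0 s | all else is in the flask from the start; the feed brings no volume worth counting |

    electrophile + nucleophile → acid set free + target (k1 = 1.3 /M/s, Ea1 = 42.0 kJ/mol)
    nucleophile + acid set free ⇌ protonated nucleophile, settled at all times (K2 = 4100 /M, ΔH2 = −82.0 kJ/mol)
    acid set free + free base ⇌ salt of the base, settled at all times (K3 = 10 /M, ΔH3 = −42.0 kJ/mol)
    2 electrophile → self-condensation product (k4 = 6.4 × 10⁻⁴ /M/s, Ea4 = 79.0 kJ/mol)
    nucleophile + protic impurity → quenched reagent (k5 = 5.2 /M/s, Ea5 = 61.0 kJ/mol)
    target → over-reaction product (k6 = 0.16 /s, Ea6 = 96.0 kJ/mol)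
    (constants at 90 °C)

- a species is counted by the electrophile in it: one self-condensation product counts as two
- where a step has two of a species, its rate is k times that concentration squared, and two are used at each turn
- all constants are for 90 °C and move with temperature by the activation energies and enthalpies

- the flask with the highest amount of target, in percent of the electrophile charged ("all alike" if they lie within 1.5 percentage points) (theta / zeta / alpha / eta / all alike)
- final target, as a percentage of the electrophile charged, in theta
- final target, as a percentage of the electrophile charged, in zeta
- final target, as a percentage of the electrophile charged, in alpha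
- final target, as a percentage of the electrophile charged, in eta

We reckon on eta, where the nucleophile stands from the start and the electrophile is fed over 2.5 s. In the first instants the fast balances share out each acid set free. In eta at the start the nucleophile takes it over the free base by 359 to one, so each electrophile turned costs two nucleophile. At the starting c(nucleophile) in eta, the protic impurity has a half-life of 1.27 s, shorter than the 5.08 s of the electrophile, so in this reckoning we charge its whole amount to the nucleophile at once. That leaves 0.0950 M to spend. Our carried quantity is the ration: the share of the electrophile charged that the nucleophile can pay for while the acid goes onto it, which is the nucleophile charge less the impurity, over twice the electrophile charge. In eta it is 47.5 %, so the nucleophile is the effective limiting reagent.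

For the middle of the run we iterate. The electrophile in eta arrives on average at half the feed time, so it has 4.75 s to react. If c(nucleophile) held at 0.0950 M, 44.4 % would turn. Spending two nucleophile per turn puts the mean c(nucleophile) at the start value less the turned amount, and going round with that gives 26.8 %, then 34.4 %. The rounds swing about a middle, and we commit to 30.6 %.

At the end of eta we reckon 0.0338 M of nucleophile. It still takes the acid over the free base by 115 to one, so the cost per turn stands. Target made evenly over 6.0 s survives over-reaction to 64.3 %, which gives 19.7 % of target in eta. By then making, 0.00305 M/s, is about as fast as over-reaction, 0.00315 M/s. Alpha's cool addition slows over-reaction more than making, with 96.0 kJ/mol against 42.0 kJ/mol, but making slows too. We expect the flasks to lie within 1.5 percentage points of one another.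

The forecast says all alike, with 20.2 % in theta, 20 % in zeta, 19.6 % in alpha and 19.7 % in eta. Its ground is that “each target costs two nucleophiles”.

The simulation gives all alike: 19.8 % in theta, 19.4 % in zeta, 19.9 % in alpha, 19.5 % in eta. The loss of electrophile to self-condensation product made no difference between the flasks. In eta 69.2 % of the electrophile stood at 6.00 s, so 30.8 % had turned, inside the ration of 47.5 %.

The neighbour flask is alpha with 0.042 M of nucleophile. Its ration is 16.0 %, and the survival of 64.3 % reckoned for eta turns that into an estimate of 10.3 % of target. The run gives 8.42 %, with 87.8 % of the electrophile left.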